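A small charge, that of the maple run, reads higher in single ring at 0.833 min than the larger charge of the alder run does at 1.33 min, and these two runs are what I have to reckon the cost of the larger charge from.

| flask | substrate | remark | time |
|---|---|---|---|
| alder | 0.025 M | the very flask that is asked about, followed so far |  |
| maple | 0.013 M | run made earlier |  |
| flask | 0.025 M |  | 8.0 min |

- alder (time / min: single ring / %, substrate / %): 0.250: 22.4, 59.9; 0.500: 31.2, 36.7; 1.33: 32.7, 8.6; 3.00: 18.5, 0.9
- maple (time / min: single ring / %, substrate / %): 0.250: 23.8, 65.3; 0.833: 42.0, 24.8; 2.50: 29.4, 1.7; 8.00: 6.6, 0.2

(readings scatter by 0.3 percentage points)

1. time up to 8.0 min at which single ring stands highest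
2. the amount of single ring, in percent of the substrate charged, at that time

- the earlier runs were read with a standard deviation of 0.3 percentage points

At 0.250 min I divide the substrate lost by the single ring standing and call this the spending number, an inverse selectivity: it reads 1.46 in the maple run and 1.79 in the alder run. A straight line through these two gives the charge penalty, the rise of the spending number per unit of c(substrate), 27.7 /M, and leaves 1.10 at vanishing charge.

I take the peak of single ring as inverse to the spending number, scaled on the highest maple reading, 42.0%. One extreme keeps the constant term and gives 55.8%; the other keeps the alder charge term and gives 88.5%. The alder flask carries both terms, so, adding the inverses, I commit to 34.2% as my estimate of its peak, lower than either extreme, and I place that peak in time between the readings at 0.500 min and 1.33 min.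

The forecast gives 35% at 0.9 min, expecting “a loss pathway of higher order”, and my figure is lower than its value.

The alder flask gives 35.2% at 0.918 min.

    2 substrate → open dimer (k = 0.250 /M/s)
    substrate + single ring → side product (k = 0.650 /M/s)
    substrate → single ring (k = 0.0220 /s)
    open dimer → ring dimer (k = 0.0130 /s)
    single ring ⇌ isomer of the product (K = 13.0, k = 0.00810 /s)
    substrate + open dimer → open trimer (k = 0.0740 /M/s)

My figure falls short of the alder flask by 1.00 point. On the neighbour charged with 0.0063 M of substrate, all else as in alder, the charge penalty gives a spending number of 1.27 and so a peak of 48.1%. That neighbour flask gives 48.4%.

The earlier runs and the new flask are simulated with constants of no real substance; the scatter is artificial.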